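**Retrosynthetic overview**
1. Disconnect the acid and phenol (ester hydrolysis and desilylation), then the C5–C6 bond by sp3–sp2 Negishi coupling. This gives chromene iodide **8** plus the (E)-vinyl iodide/(Z)-acrylate **14**.
2. Key step: **8** comes from the o-hydroxyaryl dienoate **5** by a Co(salen)–H hydrogen-atom-transfer (HAT) radical–polar-crossover oxa-cyclisation. This is the only ring-forming step; it closes the pyran ring and sets the C2 quaternary (R) ether carbon. **5** comes from aldehyde **4** by HWE, and **4** from o-cresol.
3. **14** comes from a Still–Gennari Z-olefination of aldehyde **11** (from 4-pentyn-1-ol by carboalumination) with a phosphonate alkylated by homoprenyl bromide.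

Assumption: phosphonate olefination reagents, the Co(salen) catalyst and standard organometallic reagents are purchased. The salen enantiomer that gives the (R)-ether is the one used.

---

**Step 1**
Reactants: **1** o-cresol
Product: **2** 2-hydroxy-3-methylbenzaldehyde
Conditions: MgCl2, Et3N, (CH2O)n, MeCN, reflux
Reagents that add atoms: formaldehyde, C=O
Why: Ortho-selective phenol formylation (Casiraghi/Skattebøl, Mg-phenoxide directed); the other ortho position is blocked by Me, so there is no regiochemical issue and no stereocentre.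

**Step 2**
Reactants: **2**
Product: **3** 2,5-dihydroxy-3-methylbenzaldehyde
Conditions: K2S2O8, aq. NaOH, 0 °C→rt, 24 h; then aq. HCl, 70 °C
Reagents that add atoms: potassium persulfate, [K+].[K+].[O-]S(=O)(=O)OOS(=O)(=O)[O-] (supplies the O)
Why: Elbs persulfate oxidation hydroxylates para to the phenoxide, giving the 1,4-dioxygenated pattern needed for the 6-OH; the intermediate aryl sulfate is hydrolysed by the acid treatment.

**Step 3**
Reactants: **3**
Product: **4** 2-hydroxy-5-(triisopropylsilyloxy)-3-methylbenzaldehyde
Conditions: TIPSCl (1.05 equiv), imidazole, DMF, 0 °C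
Reagents that add atoms: TIPSCl, CC(C)[Si](Cl)(C(C)C)C(C)C
Why: Chemoselective silylation of the 5-OH; the 2-OH is H-bonded to the CHO and hindered, so it stays free as the later cyclisation nucleophile.

**Step 4**
Reactants: **4**
Product: **5** ethyl (2E,4E)-5-[2-hydroxy-3-methyl-5-(TIPSO)phenyl]-3-methylpenta-2,4-dienoate
Conditions: triethyl 3-methyl-4-phosphonocrotonate, NaH (2.5 equiv), THF/DMPU, 0 °C→rt
Reagents that add atoms: triethyl 3-methyl-4-phosphonocrotonate, CCOC(=O)/C=C(C)/CP(=O)(OCC)OCC
Why: Horner–Wadsworth–Emmons olefination of the allylic phosphonate gives the E-styryl diene; excess base covers the phenol, and no stereocentre is formed.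

**Step 5** (key radical step)
Reactants: **5**
Product: **6** ethyl 2-[(2R)-6-(TIPSO)-2,8-dimethyl-2H-chromen-2-yl]acetate
Conditions: Co(salen) (5 mol%, whichever enantiomer leads to the 2R series), N-fluoro-2,4,6-trimethylpyridinium triflate (2.2 equiv), PhSiH3 (1.5 equiv), 2,6-di-tert-butylpyridine (1 equiv), PhCF3, 0 °C→rt, 12 h
Reagents that add atoms: none (only H from the silane)
Why: Proposed new method: Co–H HAT (MHAT) delivers H• to the α-carbon of the dienoate, giving a tertiary allylic/benzylic radical stabilised by the electron-rich aryl group. Rebound onto the chiral Co(III) gives a Co(IV)–allyl species (radical–polar crossover), and the pendant phenol closes the pyran at the tertiary terminus, forming the C–O bond of the C2 (R) stereocentre under catalyst control. The o-quinone-methide-like delocalisation lets the E-styryl unit equilibrate to the geometry needed for ring closure. The closest known chemistry is Co(salen) radical–polar-crossover hydroalkoxylation of alkenols to tertiary ethers and Co–H hydrofunctionalisation of dienes.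

**Step 6**
Reactants: **6**
Product: **7** 2-[(2R)-6-(TIPSO)-2,8-dimethyl-2H-chromen-2-yl]ethan-1-ol
Conditions: DIBAL-H (3 equiv), CH2Cl2, −78→−20 °C
Reagents that add atoms: none (hydride only)
Why: Ester-to-alcohol reduction; the chromene alkene and aryl silyl ether survive, and the quaternary centre is untouched. Reducing the β-aryloxy ester here also removes any retro-oxa-Michael risk.

**Step 7**
Reactants: **7**
Product: **8** (2R)-2-(2-iodoethyl)-6-(TIPSO)-2,8-dimethyl-2H-chromene
Conditions: I2, PPh3, imidazole, CH2Cl2, 0 °C
Reagents that add atoms: iodine, II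
Why: Appel iodination (SN2 at the primary carbon); the imidazole-buffered conditions protect the acid-sensitive chromene.

**Step 8**
Reactants: **9** 4-pentyn-1-ol
Product: **10** (4E)-5-iodo-4-methylpent-4-en-1-ol
Conditions: Cp2ZrCl2 (10 mol%), AlMe3 (3 equiv), CH2Cl2, rt; then I2, THF, −30 °C
Reagents that add atoms: trimethylaluminium, C[Al](C)C (supplies the vinyl Me); iodine, II
Why: Negishi Zr-catalysed syn-methylalumination followed by iodinolysis sets the E-trisubstituted C6=C7 alkene.

**Step 9**
Reactants: **10**
Product: **11** (4E)-5-iodo-4-methylpent-4-enal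
Conditions: Dess–Martin periodinane, NaHCO3, CH2Cl2, 0 °C
Reagents that add atoms: none
Why: Mild alcohol oxidation that leaves the vinyl iodide and its geometry intact.

**Step 10**
Reactants: **12** 5-bromo-2-methylpent-2-ene
Product: **13** methyl 2-[bis(2,2,2-trifluoroethoxy)phosphoryl]-6-methylhept-5-enoate
Conditions: methyl P,P-bis(trifluoroethyl)phosphonoacetate, NaH, NaI (cat.), DMF, 0→50 °C
Reagents that add atoms: methyl bis(trifluoroethyl)phosphonoacetate, COC(=O)CP(=O)(OCC(F)(F)F)OCC(F)(F)F
Why: Mono-C-alkylation of the stabilised phosphonate carbanion (SN2) installs the C12–C15 prenyl-type terminus and the acid carbon.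

**Step 11**
Reactants: **11** + **13**
Product: **14** methyl (2Z,6E)-7-iodo-6-methyl-2-(4-methylpent-3-en-1-yl)hepta-2,6-dienoate
Conditions: KHMDS, 18-crown-6, THF, −78 °C, 3 h
Reagents that add atoms: none
Why: Still–Gennari HWE olefination with the electron-poor phosphonate gives the kinetic Z-trisubstituted acrylate, with the ester cis to C9 as in the target.

**Step 12**
Reactants: **8** + **14**
Product: **15** methyl (2Z,6E)-9-[(2R)-6-(TIPSO)-2,8-dimethyl-2H-chromen-2-yl]-6-methyl-2-(4-methylpent-3-en-1-yl)nona-2,6-dienoate
Conditions: (i) Zn dust, LiCl, TMSCl/BrCH2CH2Br (cat.), THF, 40 °C; (ii) **14**, Pd(PPh3)4 (5 mol%), THF, 25 °C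
Reagents that add atoms: none (Zn is lost as ZnI2)
Why: Negishi coupling of a primary alkylzinc with the vinyl iodide retains both alkene geometries; the C2 quaternary centre is remote and not involved.

**Step 13**
Reactants: **15**
Product: **16** (R)-sargachromenol
Conditions: LiOH·H2O, THF/MeOH/H2O, 50 °C, 16 h, under argon; then TBAF, THF, 0 °C; then aq. NaH2PO4 to pH 3
Reagents that add atoms: water/hydroxide, O (becomes the carboxylic acid OH)
Why: Saponification of the methyl ester and fluoride cleavage of the aryl silyl ether give the acid and free 6-OH; no stereocentre or alkene is involved.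

---

**Compound list**

| # | Name | SMILES | Role |
|---|---|---|---|
| 1 | o-cresol | Cc1ccccc1O | starting material |
| 2 | 2-hydroxy-3-methylbenzaldehyde | Cc1cccc(C=O)c1O | intermediate |
| 3 | 2,5-dihydroxy-3-methylbenzaldehyde | Cc1cc(O)cc(C=O)c1O | intermediate |
| 4 | 2-hydroxy-5-(TIPSO)-3-methylbenzaldehyde | Cc1cc(O[Si](C(C)C)(C(C)C)C(C)C)cc(C=O)c1O | intermediate |
| 5 | ethyl (2E,4E)-dienoate | CCOC(=O)/C=C(C)/C=C/c1cc(O[Si](C(C)C)(C(C)C)C(C)C)cc(C)c1O | intermediate |
| 6 | ethyl (R)-chromenylacetate | CCOC(=O)C[C@]1(C)C=Cc2cc(O[Si](C(C)C)(C(C)C)C(C)C)cc(C)c2O1 | intermediate |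
| 7 | (R)-chromenylethanol | OCC[C@]1(C)C=Cc2cc(O[Si](C(C)C)(C(C)C)C(C)C)cc(C)c2O1 | intermediate |
| 8 | (R)-2-(2-iodoethyl)chromene | ICC[C@]1(C)C=Cc2cc(O[Si](C(C)C)(C(C)C)C(C)C)cc(C)c2O1 | intermediate |
| 9 | 4-pentyn-1-ol | C#CCCCO | starting material |
| 10 | (4E)-5-iodo-4-methylpent-4-en-1-ol | OCCC/C(C)=C/I | intermediate |
| 11 | (4E)-5-iodo-4-methylpent-4-enal | O=CCC/C(C)=C/I | intermediate |
| 12 | 5-bromo-2-methylpent-2-ene | BrCCC=C(C)C | starting material |
| 13 | alkylated Still–Gennari phosphonate | COC(=O)C(CCC=C(C)C)P(=O)(OCC(F)(F)F)OCC(F)(F)F | intermediate |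
| 14 | methyl (2Z,6E)-7-iodo-6-methyl-2-(4-methylpent-3-enyl)hepta-2,6-dienoate | CC(C)=CCC/C(=C/CC/C(C)=C/I)C(=O)OC | intermediate |
| 15 | methyl ester, TIPS ether of the target | CC(C)=CCC/C(=C/CC/C(C)=C/CC[C@]1(C)C=Cc2cc(O[Si](C(C)C)(C(C)C)C(C)C)cc(C)c2O1)C(=O)OC | intermediate |
| 16 | (R)-sargachromenol | CC(C)=CCC/C(=C/CC/C(C)=C/CC[C@]1(C)C=Cc2cc(O)cc(C)c2O1)C(=O)O | target |

---

**Totals:** 13 steps in total; longest linear sequence 9 steps (1→2→3→4→5→6→7→12→13).

**Three steps most likely to fail**
1. **Step 5** (enantioselective Co–H radical–polar-crossover cyclisation). The electron-rich silyloxyphenol may be oxidised by the N–F oxidant, and the regiochemistry of HAT, the ee and a racemic acid-promoted background reaction are all uncertain.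
   Fallback: cyclise **5** to racemic **6** with catalytic Brønsted acid, then resolve **6** or **7** by preparative chiral-phase SFC and continue.
2. **Steps 10–11** (alkylation of the Still–Gennari phosphonate, then its Z-selectivity with an α-alkyl group).
   Fallback: use an E-selective HWE with alkylated triethyl phosphonoacetate, then E→Z photoisomerisation of the acrylate and AgNO3–silica separation of the isomers.
3. **Step 2** (low-yielding Elbs oxidation).
   Fallback: oxidise o-cresol with Fremy's salt to toluquinone, reduce with Na2S2O4, mono-silylate, then ortho-formylate (MgCl2/CH2O) to reach **4**.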